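(All runs stem from a simulated flask from invented constants; scatter was added.)

Early in the closed epsilon run target reads 0 % at 0.333 h, yet at 1.50 h it reads 26.0 %. Target that appears late and then multiplies suggests self-feeding growth (autocatalysis), and the set-ups below are judged on that reading.

| setting | delta | zeta | epsilon | midnight | autumn | spring | dusk |
|---|---|---|---|---|---|---|---|
| substrate | 0.020 M | 0.020 M | 0.020 M | 0.020 M | 0.020 M | 0.020 M (fed, over 2.00 h) | 0.020 M |
| partner | 0.030 M | 0.042 M | 0.066 M | 0.0300 M (fed, over 2.00 h) | 0.0300 M | 0.0300 M | 0.0300 M |
| remark | run made earlier | run made earlier | run made earlier | a stirred flask in which partner is dosed at a steady rate over 2.00 h without added volume, worked up at 2.5 h | everything together in a closed stirred flask, run for 2.5 h | all but substrate at the start; substrate goes in evenly over 2.00 h, the run ends at 2.5 h | a single well-mixed tank run continuously and read at steady state, 2.5 h in it on average |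
| time |  |  |  | 2.5 h | 2.5 h | 2.5 h |  |

delta run (percent of the substrate charged)

| time / min | target / % | substrate / % |
|---|---|---|
| 8.00 | 0.7 | 99.8 |
| 15.0 | 0.1 | 100.1 |
| 40.0 | 0 | 99.5 |
| 90.0 | 0.3 | 99.7 |

zeta run (percent of the substrate charged)

| time / h | target / % | substrate / % |
|---|---|---|
| 0.200 | 0 | 100.9 |
| 0.500 | 0 | 99.9 |
| 1.00 | 1.4 | 99.0 |
| 2.50 | 9.1 | 86.6 |

epsilon run (percent of the substrate charged)

| time / h | target / % | substrate / % |
|---|---|---|
| 0.333 | 0 | 99.2 |
| 0.833 | 2.1 | 96.9 |
| 1.50 | 26.0 | 63.4 |
| 2.50 | 72.8 | 16.8 |

(each reading ± 0.3 percentage points)

- the set-up with the highest amount of target at the outlet or at the end, in percent of the substrate put in ("none" if the first two lie within 2 percentage points) (midnight / autumn / spring / dusk / none)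
- amount of target at the outlet or at the end, in percent of the substrate put in, midnight
- amount of target at the outlet or at the end, in percent of the substrate put in, autumn
- amount of target at the outlet or at the end, in percent of the substrate put in, spring
- amount of target at the outlet or at the end, in percent of the substrate put in, dusk

- the stated concentrations are those of everything mixed, before any reaction; amounts are the same in each set-up
- the analysis behind the earlier runs scatters by 0.3 percentage points, standard deviation
- the feed brings no volume worth counting
- the earlier runs were made in a closed, stirred flask

Let g be the growth rate of target, read from the steep stretch of a run. Epsilon gives 3.77 h⁻¹ and zeta gives 1.25 h⁻¹, so g goes roughly as partner to the power 2.45, and at 0.0300 M it comes to 0.548 h⁻¹.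

Follow one unit of target in the dusk tank, where the mean stay τ is 2.5 h. It makes more target at rate g, or it leaves at rate 1/τ. The product gτ comes to 1.37, and this is N, the return number: the new target one unit makes before it leaves. N stands above one, so by this reckoning each unit in dusk more than replaces itself.

The objection is delta, which shows no growth at this partner level. Over 90.0 min, however, g multiplies target by only 2.28. Extrapolating back to the start gives a seed of 0.0907 % from epsilon and 0.402 % from zeta. Delta should then end between 0.206 % and 0.915 %, against a reading of 0.3 % with scatter 0.3 percentage points, which favours the lower seed but does not refute g.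

A second objection is that conversion in the tank lowers substrate and partner, and so N. Taking N down to one gives about 10.2 % for dusk. In autumn the same N acts once, as a factor 3.94 on the seed, which gives 0.357 % to 1.58 %. Midnight and spring, with one reagent held under its charge for 2.00 h, are put below autumn.

The forecast gives 0.1 % for midnight, 0.6 % for autumn, 0.4 % for spring and 8 % for dusk, so it names dusk, saying that the tank “holds aged, already active material”.

    partner → decomposed reagent (k = 0.537 h⁻¹)
    substrate + partner → target + released group (k = 0.00950 M⁻¹ h⁻¹)
    substrate + partner + released group → target + 2 released group (k = 12600 M⁻² h⁻¹)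
    substrate + released group ⇌ idle adduct, settled at all times (K = 49.9 M⁻¹)

Midnight gives 0.309 %, autumn 1.33 %, spring 0.103 % and dusk 60.9 %, so dusk comes first. With N at 1.37, dusk stands 51 points above the reckoned 10.2 %, while autumn lies inside its span of 0.357 % to 1.58 %, reckoned with the factor 3.94. In autumn the half-life of substrate by the plain step with partner alone is 100 d, whereas that of partner by decomposition alone is far shorter, at 1.3 h. Autumn's 2.5 h spans 1.92 of those partner half-lives.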